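Over 20 min at constant temperature, the question for the next run is whether the charge of solid second nucleophile is worth changing.

the same everywhere: substrate 0.50 mM
- Wednesday's: first nucleophile 0.55 mM; solid second nucleophile 0.32 mM; run made earlier
- Thursday's: first nucleophile 0.55 mM; solid second nucleophile 0.71 mM; run made earlier
- flask: first nucleophile 0.550 mM; solid second nucleophile 0.475 mM; time 20 min

| run | time / min | other capture product / % | target / % | substrate / % |
|---|---|---|---|---|
| Wednesday's | 1.50 | 6.0 | 34.6 | 12.5 |
| Wednesday's | 2.50 | 7.3 | 37.5 | 3.0 |
| Wednesday's | 4.00 | 7.4 | 37.7 | 0.2 |
| Wednesday's | 8.00 | 7.9 | 38.3 | 0.1 |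
| Wednesday's | 12.0 | 7.8 | 38.4 | 0.1 |
| Wednesday's | 20.0 | 7.4 | 37.8 | 0.2 |
| Thursday's | 1.33 | 5.4 | 33.5 | 15.3 |
| Thursday's | 4.00 | 7.5 | 38.8 | 0 |
| Thursday's | 8.00 | 8.3 | 38.1 | 0.2 |
| Thursday's | 10.0 | 8.2 | 37.9 | 0 |
| Thursday's | 15.0 | 7.4 | 38.1 | 0.1 |
| Thursday's | 20.0 | 7.9 | 38.5 | 0 |

(each reading ± 0.3 percentage points)

* share of other capture product in other capture product plus target at 1.5 s
* share of other capture product in other capture product plus target at 20 min
* which of other capture product and target there is more of at 20 min

- solid, in amounts per volume of the solution: solid second nucleophile
- steps that have been proposed: substrate -> intermediate; first nucleophile + intermediate -> target; second nucleophile + intermediate -> other capture product; intermediate -> solvolysis product; solid second nucleophile <-> second nucleophile; first nucleophile <-> dormant form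
- at the start none of the solid second nucleophile is in solution

From 4.00 min on, the substrate reads near zero in both runs. The ratio ρ of other capture product to target, averaged over those readings, is 0.200 on Wednesday and 0.205 on Thursday. These stand within what a scatter of 0.3 percentage points per reading allows, although the solid charge went from 0.32 mM to 0.71 mM. So ρ reads as zero order in the solid charge: the concentration that matters appears to be the dissolved second nucleophile, which seems to stop at one level in both runs. Each capture step, as proposed, is first order in its nucleophile, so with the dissolved second nucleophile held at that level, ρ should fall as the first nucleophile charge rises. The quantity to carry is therefore the capture level C, the plateau ρ multiplied by the first nucleophile charge, here 0.112 mM.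

The flask's solid charge of 0.475 mM lies between the two tested charges, so it can be left as it is. My reckoning for the share at 20 min is C/(C + first nucleophile charge) = 16.9%, with target ahead because ρ is below unity. At 1.5 s the share should lie lower: none of the solid second nucleophile is in solution at the start, and Wednesday's reading at 1.50 min still gives 14.8%, below the plateau.

The forecast gives 3%, 16.9% and target, noting that “The final share of other capture product is the same in both runs”.

The flask gives 0.454% at 1.5 s, 16.9% at 20 min, and target in the lead. At 20.0 min the second nucleophile stands at 0.180 mM, with 53.9% of the solid charge still undissolved.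

    substrate → intermediate (k = 0.0233 s⁻¹)
    first nucleophile + intermediate → target (k = 32400 L mol⁻¹ s⁻¹)
    second nucleophile + intermediate → other capture product (k = 21300 L mol⁻¹ s⁻¹)
    intermediate → solvolysis product (k = 11.5 s⁻¹)
    solid second nucleophile ⇌ second nucleophile, rate k5*(cs5 - [second nucleophile]) while solid is left; crystals form when [second nucleophile] > cs5 (solubility = 0.180 mM, k = 0.0204 s⁻¹)
    first nucleophile ⇌ dormant form (K = 0.802, k = 0.502 s⁻¹)

The flask's own end amounts return C as 0.112 mM. For the neighbour charged with 0.94 mM of first nucleophile, the C read from the earlier runs gives a share of 10.6%, and that flask stands at 10.5%.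

The readings are calculated from invented constants, and the scatter is random.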